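**Plan** (locants C1–C15 are germacrane locants of the target; see remarks)
1. Retrosynthetic cuts, in order: C1–C2 (two-carbon bridge of the oxygen-bridged bicycle), C4=C5 (nine-membered cyclic ether), C6–C7 with O6–C12 (methylene lactone), C9–C10, O–C3, and the C8 ester.
2. Forward: ethyl lactate and an isopropenyl oxirane give a 1,4-dioxan-2-one that already holds the C3–O–C10 ether. C9–C7 are added at C10, a Barbier reaction with acrolein builds the cis α-methylene lactone with a C6 vinyl group, ring-closing metathesis gives the oxonene (O, C3–C10, C4=C5), a second metathesis joins C2 to C1, and C1 is reduced.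
3. Stereocentres: C3 from ligand control in a zerovalent-palladium allylic etherification; C10 from enolate alkylation anti to the C3 substituent on the dioxanone; C8 from (R)-solketal; C6/C7 from a chair allylindium addition directed by C8; C1 from a CBS reduction.
4. Enabling feature: O, C3 and C10 of the tetrahydrofuran are already members of the unstrained oxonene and carry, 1,3 across the ring oxygen, a vinyl group (C2) and an acetyl-derived silyl enol ether (C1). Joining C2 to C1 closes the five-membered ring and the ten-membered carbocycle C1–C10 at once; since the configurations at C3 and C10 are set in steps 1 and 3, the closure can only give the bicycle in which C4 and C9 are trans across the tetrahydrofuran.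
5. Helpers: the lactate carboxyl (C1) serves as the dioxanone lactone for the alkylation, then as an acetyl group whose methyl carbon leaves as ethylene; the silyl enol ether is hydrolysed after the closure.

Key step: step 17

Remark on the structure: in the target, C4 (on C3) and C9 (on C10) lie on opposite faces of the tetrahydrofuran ring (a trans-bridged, inside–outside 11-oxabicyclo[6.2.1]undecene) and the lactone is cis-fused. The route is designed for exactly this isomer: (1S,3S,6S,7R,8R,10R), 4Z, (Z)-2-methylbut-2-enoate.
Remark on materials and names: rac-2-(prop-1-en-2-yl)oxirane 2 is taken as a purchasable building block. Locant map: C1 carbinol (from the lactate carboxyl), C2 methylene, C3 ether CH, C4(=C5) bearing C15, C6 lactone O–CH, C7, C8 ester O–CH, C9, C10 quaternary ether carbon bearing C14, C11/C12/C13 acrylate unit. Descriptors in names of 13–31 use these locants. TBS = tert-butyldimethylsilyl, TES = triethylsilyl.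

**Step 1**
Reactants: 1 ethyl (S)-lactate; 2 rac-2-(prop-1-en-2-yl)oxirane
Product: 4 (3S,5R)-3-methyl-5-(prop-1-en-2-yl)-1,4-dioxan-2-one, via hydroxy ester 3 (not isolated)
Conditions: Pd2(dba)3·CHCl3 (1 mol%), (S,S)-DACH-phenyl bisphosphine ligand [(1S,2S)-N,N'-bis(2-diphenylphosphinobenzoyl)cyclohexane-1,2-diamine, 3 mol%], Et3B (2 mol%), CH2Cl2, rt; then CSA (10 mol%), 40 °C
Reagents that add atoms: none
Why: Zerovalent palladium ionizes both enantiomers of 2 to an equilibrating π-allyl/alkoxide pair, the boron ate complex of the lactate hydroxyl delivers oxygen to the allyl terminus next to the alkoxide (branched ether), the chiral ligand sets C3 (its antipode is used should the sense prove opposite), and acid closes the six-membered lactone (Tsuji–Trost allylic etherification run as a dynamic kinetic asymmetric transformation, then lactonization).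

**Step 2**
Reactants: 5 (R)-solketal
Product: 6 [(4S)-2,2-dimethyl-1,3-dioxolan-4-yl]methyl trifluoromethanesulfonate
Conditions: Tf2O, 2,6-lutidine, CH2Cl2, −78 °C
Reagents that add atoms: trifluoromethanesulfonic anhydride, O=S(=O)(OS(=O)(=O)C(F)(F)F)C(F)(F)F
Why: Sulfonylation of the primary alcohol leaves the stereocentre untouched and gives an electrophile reactive enough for a hindered enolate (triflate formation).

**Step 3**
Reactants: 4 dioxanone; 6 triflate
Product: 8 (3R,5R)-3-{[(4R)-2,2-dimethyl-1,3-dioxolan-4-yl]methyl}-3-methyl-5-(prop-1-en-2-yl)-1,4-dioxan-2-one, via lithium enolate 7 (not isolated)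
Conditions: LDA, THF, −78 °C; then 6, DMPU, −78 → −40 °C
Reagents that add atoms: none
Why: The lithium enolate of the 1,4-dioxan-2-one displaces the primary triflate on the face anti to the pseudoequatorial isopropenyl group on C3, which sets the quaternary C10 with C9 trans to C4, while C8 arrives unchanged from 6 (diastereoselective alkylation of a cyclic α-alkoxy lactone enolate).

**Step 4**
Reactants: 8 acetonide
Product: 9 (3R,5R)-3-[(2R)-2,3-dihydroxypropyl]-3-methyl-5-(prop-1-en-2-yl)-1,4-dioxan-2-one
Conditions: AcOH/H2O (4:1), rt, short reaction time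
Reagents that add atoms: none
Why: Mild aqueous acid cleaves the terminal acetonide and should leave the lactone in place, acyl transfer to the new secondary hydroxyl needing stronger acid or base (acetal hydrolysis).

**Step 5**
Reactants: 9 diol
Product: 11 (3R,5R)-3-[(2R)-2-(TBS-oxy)-3-(TES-oxy)propyl]-3-methyl-5-(prop-1-en-2-yl)-1,4-dioxan-2-one, via triethylsilyl ether 10 (not isolated)
Conditions: TESCl (1.05 equiv), imidazole, CH2Cl2, −40 °C; then TBSOTf, 2,6-lutidine, −40 → 0 °C
Reagents that add atoms: chlorotriethylsilane, CC[Si](Cl)(CC)CC; tert-butyldimethylsilyl triflate, CC(C)(C)[Si](C)(C)OS(=O)(=O)C(F)(F)F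
Why: Kinetic silylation takes the primary hydroxyl (C7–O) first and the silyl triflate then caps the secondary C8 hydroxyl, which marks C7–O for selective oxidation later (chemoselective silyl ether formation).

**Step 6**
Reactants: 11 lactone
Product: 13 methyl ketone (3R,8R,10R) with C2–OTBS C8–OTBS C7–OTES, via lactol 12 (not isolated)
Conditions: MeLi (1.1 equiv), THF, −78 °C; aq. NH4Cl; then TBSCl, imidazole, DMF, rt
Reagents that add atoms: methyllithium, [Li]C; tert-butylchlorodimethylsilane, CC(C)(C)[Si](C)(C)Cl
Why: At −78 °C methyllithium adds once because the tetrahedral lithium hemiketal is stable, and silylation of the primary hydroxyl of the open keto alcohol tautomer pulls lactol 12 over to the methyl ketone (organolithium addition to a lactone, then silyl ether formation).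

**Step 7**
Reactants: 13 methyl ketone
Product: 14 α-silyloxy aldehyde (3R,8R,10R) with C7 as CHO
Conditions: (COCl)2, DMSO, CH2Cl2, −78 → −30 °C; Et3N
Reagents that add atoms: none
Why: Activated DMSO cleaves and oxidizes the primary triethylsilyl ether in one operation while both TBS ethers stay (Swern oxidation of a silyl ether).

**Step 8**
Reactants: 14 aldehyde; 15 methyl acrylate
Product: 16 allylic alcohol (3R,8R,10R; C7 epimers) with C7(OH)–C11(=C13H2)–CO2Me
Conditions: DABCO (1 equiv), methyl acrylate (neat, excess), rt
Reagents that add atoms: none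
Why: The amine adds to the acrylate and the resulting enolate adds to the inductively activated aldehyde; the new C7 carbinol need not be controlled because C7 becomes sp2 in step 9 (Morita–Baylis–Hillman reaction).

**Step 9**
Reactants: 16 allylic alcohol
Product: 17 (Z)-2-(bromomethyl)enoate (3R,8R,10R)
Conditions: NBS, Me2S, CH2Cl2, 0 °C → rt
Reagents that add atoms: N-bromosuccinimide, O=C1CCC(=O)N1Br
Why: The alcohol is activated as an alkoxysulfonium salt and bromide attacks the methylene terminus with allylic transposition to the thermodynamically preferred Z enoate (Corey–Kim-type SN2′ bromination).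

**Step 10**
Reactants: 17 allylic bromide; 18 acrolein
Product: 20 cis α-methylene-γ-lactone keto alcohol (3R,6S,7S,8R,10R) with C6 vinyl and free C2–OH (in equilibrium with its six-membered lactol), via hydroxy ester 19 (not isolated)
Conditions: In powder, acrolein (5 equiv), THF/H2O (1:1), rt; then 1 M HCl, THF, rt
Reagents that add atoms: none
Why: The allylindium reagent adds to acrolein through its γ-carbon (C7) in a chair transition state; the Z allyl geometry gives the syn adduct (cis lactone), and the aldehyde approaches C7 anti to the C9 chain with H8 eclipsing the alkene, while the hindered C1 ketone is far less reactive than acrolein; acid then closes the γ-lactone and removes only the primary TBS group (Barbier allylation, then lactonization).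

**Step 11**
Reactants: 20 diene
Product: 21 oxonene alcohol (3R,6S,7S,8R,10R; 4Z)
Conditions: second-generation Grubbs catalyst (10 mol%), 1,4-benzoquinone (20 mol%), toluene (1 mM), 80 °C
Reagents that add atoms: none
Why: The ruthenium alkylidene formed at the C6 vinyl group closes onto the isopropenyl group to give the nine-membered cyclic ether, whose ring size enforces the Z trisubstituted C4=C5 bond, the cis-fused lactone preorganizing the chain (ring-closing metathesis).

**Step 12**
Reactants: 21 alcohol
Product: 22 oxonene aldehyde (3R,6S,7S,8R,10R) with C2 as CHO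
Conditions: Dess–Martin periodinane, NaHCO3, CH2Cl2, 0 °C; used crude
Reagents that add atoms: none
Why: Buffered hypervalent iodine oxidation converts the only free hydroxyl into the aldehyde under non-basic conditions that spare the C3 stereocentre (Dess–Martin oxidation).

**Step 13**
Reactants: 22 aldehyde
Product: 23 oxonene with C3 vinyl (3S,6S,7S,8R,10R)
Conditions: CH2I2, Zn dust, Ti(OiPr)4, THF, rt
Reagents that add atoms: diiodomethane, ICI
Why: The non-basic geminal dizinc reagent methylenates the aldehyde in preference to the methyl ketone and the lactone and can neither epimerize C3 nor add to the methylene lactone (Takai methylenation).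

**Step 14**
Reactants: 23 silyl ether
Product: 24 C8 alcohol (3S,6S,7R,8R,10R)
Conditions: HF·pyridine, pyridine, THF, 0 °C → rt
Reagents that add atoms: none
Why: Fluoride cleaves the remaining silyl ether and frees the C8 hydroxyl as the only hydroxyl for acylation (desilylation).

**Step 15**
Reactants: 24 alcohol; 25 angelic acid
Product: 27 C8 angelate (3S,6S,7R,8R,10R), via mixed anhydride 26 (not isolated)
Conditions: 25, 2,4,6-trichlorobenzoyl chloride, Et3N, toluene, rt; then 24, DMAP, toluene, 60 °C
Reagents that add atoms: none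
Why: The mixed anhydride acylates the secondary C8 hydroxyl under conditions that keep the Z geometry of the angelate (Yamaguchi esterification).

**Step 16**
Reactants: 27 methyl ketone
Product: 28 triethylsilyl enol ether (3S,6S,7R,8R,10R) with C10–C1(OTES)=CH2
Conditions: TESOTf, Et3N, CH2Cl2, −78 °C
Reagents that add atoms: triethylsilyl triflate, CC[Si](CC)(CC)OS(=O)(=O)C(F)(F)F
Why: Soft enolization can only go toward the methyl group because C10 is quaternary, which gives the 2-silyloxyalkene needed as metathesis partner (silyl enol ether formation).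

**Step 17**
Reactants: 28 silyl enol ether
Product: 30 bicyclic ketone (3S,6S,7R,8R,10R) with C1=O and C2H2, via cyclic silyl enol ether 29 (not isolated)
Conditions: second-generation Hoveyda–Grubbs catalyst (20 mol%), 1,4-benzoquinone, toluene (0.5 mM), 100 °C, argon purge; then AcOH/THF/H2O, 0 °C
Reagents that add atoms: none
Why: The ruthenium alkylidene forms at the monosubstituted C3 vinyl group (C2) and undergoes [2+2] cycloaddition and cycloreversion with the 1,1-disubstituted silyl enol ether on C10 (C1), giving the C1=C2 bond of 29 and ethylene, whose loss makes the closure irreversible; the closest known reaction type is ring-closing metathesis of silyl enol ethers with terminal olefins to five- to seven-membered cyclic enol ethers, and metathesis is also an established way to close trans-bridged bicycles whose bridgehead configurations are set before the ring closure. This one event closes the 2,5-dihydrofuran (O–C3–C2–C1–C10, a five-membered closure between the sp2 ends of the two arms) and with it the ten-membered carbocycle C1–C10 of the 11-oxabicyclo[6.2.1]undecene. No stereocentre is created: C3 and C10, set in steps 1 and 3 and not epimerizable under these neutral conditions, dictate that C4 and C9 end up trans across the new ring. The step needs closure onto the enol ether and not onto the lactone methylene (C13) or between molecules: the five-membered ring is kinetically favoured, the C11=C13 group sits on the opposite face of the oxonene from the C3 vinyl group, C4=C5 and the angelate are trisubstituted and inert, and high dilution suppresses dimerization. Mild acid then hydrolyses the silyl enol ether to ketone 30, which is reduced at once because a β-alkoxy ketone in a strained ring is prone to retro-oxa-Michael opening.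

**Step 18**
Reactants: 30 ketone
Product: 31 target (1S,3S,6S,7R,8R,10R)
Conditions: (R)-2-methyl-CBS-oxazaborolidine (0.5 equiv), catecholborane, toluene, −78 °C
Reagents that add atoms: none
Why: Catalyst-controlled hydride delivery to a ketone flanked by a quaternary carbon (large) and a methylene (small) should give the 1S alcohol, on the face not shielded by C14 and C4, and catecholborane at −78 °C leaves the methylene lactone and the angelate alone (Corey–Bakshi–Shibata reduction).

**Compound list**
1 | ethyl (S)-lactate | C[C@H](O)C(=O)OCC | starting material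
2 | rac-2-(prop-1-en-2-yl)oxirane | CC(=C)C1CO1 | starting material
3 | ethyl (2S)-2-{[(2R)-1-hydroxy-3-methylbut-3-en-2-yl]oxy}propanoate | CCOC(=O)[C@H](C)O[C@@H](CO)C(C)=C | intermediate
4 | (3S,5R)-3-methyl-5-(prop-1-en-2-yl)-1,4-dioxan-2-one | CC(=C)[C@@H]1COC(=O)[C@H](C)O1 | intermediate
5 | (R)-solketal, (R)-(2,2-dimethyl-1,3-dioxolan-4-yl)methanol | OC[C@@H]1COC(C)(C)O1 | starting material
6 | [(4S)-2,2-dimethyl-1,3-dioxolan-4-yl]methyl trifluoromethanesulfonate | FC(F)(F)S(=O)(=O)OC[C@@H]1COC(C)(C)O1 | intermediate
7 | lithium enolate of 4 | CC(=C)[C@@H]1COC(O[Li])=C(C)O1 | intermediate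
8 | (3R,5R)-3-{[(4R)-2,2-dimethyl-1,3-dioxolan-4-yl]methyl}-3-methyl-5-(prop-1-en-2-yl)-1,4-dioxan-2-one | CC(=C)[C@@H]1COC(=O)[C@@](C)(C[C@@H]2COC(C)(C)O2)O1 | intermediate
9 | (3R,5R)-3-[(2R)-2,3-dihydroxypropyl]-3-methyl-5-(prop-1-en-2-yl)-1,4-dioxan-2-one | CC(=C)[C@@H]1COC(=O)[C@@](C)(C[C@@H](O)CO)O1 | intermediate
10 | (3R,5R)-3-[(2R)-2-hydroxy-3-(triethylsilyloxy)propyl]-3-methyl-5-(prop-1-en-2-yl)-1,4-dioxan-2-one | CC(=C)[C@@H]1COC(=O)[C@@](C)(C[C@@H](O)CO[Si](CC)(CC)CC)O1 | intermediate
11 | (3R,5R)-3-[(2R)-2-(tert-butyldimethylsilyloxy)-3-(triethylsilyloxy)propyl]-3-methyl-5-(prop-1-en-2-yl)-1,4-dioxan-2-one | CC(=C)[C@@H]1COC(=O)[C@@](C)(C[C@@H](O[Si](C)(C)C(C)(C)C)CO[Si](CC)(CC)CC)O1 | intermediate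
12 | lactol from 11 (2-hydroxy-2-methyl-1,4-dioxane, anomers) | CC(=C)[C@@H]1COC(C)(O)[C@@](C)(C[C@@H](O[Si](C)(C)C(C)(C)C)CO[Si](CC)(CC)CC)O1 | intermediate
13 | methyl ketone (3R,8R,10R): C10 bears CH3, acetyl, C9 and O–C3; C3 bears isopropenyl and CH2OTBS; C8–OTBS; C7–OTES | CC(=C)[C@H](CO[Si](C)(C)C(C)(C)C)O[C@](C)(C[C@@H](O[Si](C)(C)C(C)(C)C)CO[Si](CC)(CC)CC)C(C)=O | intermediate
14 | aldehyde (3R,8R,10R): as 13 with C7 as CHO | CC(=C)[C@H](CO[Si](C)(C)C(C)(C)C)O[C@](C)(C[C@@H](O[Si](C)(C)C(C)(C)C)C=O)C(C)=O | intermediate
15 | methyl acrylate | C=CC(=O)OC | starting material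
16 | Morita–Baylis–Hillman adduct (3R,8R,10R; C7 epimers) | CC(=C)[C@H](CO[Si](C)(C)C(C)(C)C)O[C@](C)(C[C@@H](O[Si](C)(C)C(C)(C)C)C(O)C(=C)C(=O)OC)C(C)=O | intermediate
17 | methyl (Z)-2-(bromomethyl)enoate (3R,8R,10R), C7=C11 | CC(=C)[C@H](CO[Si](C)(C)C(C)(C)C)O[C@](C)(C[C@@H](O[Si](C)(C)C(C)(C)C)/C=C(\CBr)C(=O)OC)C(C)=O | intermediate
18 | acrolein | C=CC=O | starting material
19 | syn homoallylic alcohol ester (3R,6S,7S,8R,10R) | C=C[C@H](O)[C@H](C(=C)C(=O)OC)[C@H](O[Si](C)(C)C(C)(C)C)C[C@@](C)(O[C@@H](CO[Si](C)(C)C(C)(C)C)C(C)=C)C(C)=O | intermediate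
20 | cis α-methylene-γ-lactone keto alcohol (3R,6S,7S,8R,10R), C6 vinyl, C8–OTBS, free C2–OH | C=C1C(=O)O[C@@H](C=C)[C@H]1[C@H](O[Si](C)(C)C(C)(C)C)C[C@@](C)(O[C@@H](CO)C(C)=C)C(C)=O | intermediate
21 | oxonene alcohol (3R,6S,7S,8R,10R; 4Z) | C=C1C(=O)O[C@H]2/C=C(/C)[C@H](CO)O[C@@](C)(C(C)=O)C[C@@H](O[Si](C)(C)C(C)(C)C)[C@@H]12 | intermediate
22 | oxonene aldehyde (3R,6S,7S,8R,10R) | C=C1C(=O)O[C@H]2/C=C(/C)[C@H](C=O)O[C@@](C)(C(C)=O)C[C@@H](O[Si](C)(C)C(C)(C)C)[C@@H]12 | intermediate
23 | oxonene with C3 vinyl and C10 acetyl (3S,6S,7S,8R,10R) | C=C1C(=O)O[C@H]2/C=C(/C)[C@H](C=C)O[C@@](C)(C(C)=O)C[C@@H](O[Si](C)(C)C(C)(C)C)[C@@H]12 | intermediate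
24 | C8 alcohol (3S,6S,7R,8R,10R) | C=C1C(=O)O[C@H]2/C=C(/C)[C@H](C=C)O[C@@](C)(C(C)=O)C[C@@H](O)[C@@H]12 | intermediate
25 | angelic acid, (Z)-2-methylbut-2-enoic acid | C/C=C(/C)C(=O)O | starting material
26 | angelic 2,4,6-trichlorobenzoic anhydride | C/C=C(/C)C(=O)OC(=O)c1c(Cl)cc(Cl)cc1Cl | intermediate
27 | C8 angelate (3S,6S,7R,8R,10R) | C=C1C(=O)O[C@H]2/C=C(/C)[C@H](C=C)O[C@@](C)(C(C)=O)C[C@@H](OC(=O)/C(C)=C\C)[C@@H]12 | intermediate
28 | triethylsilyl enol ether (3S,6S,7R,8R,10R) | C=C1C(=O)O[C@H]2/C=C(/C)[C@H](C=C)O[C@@](C)(C(=C)O[Si](CC)(CC)CC)C[C@@H](OC(=O)/C(C)=C\C)[C@@H]12 | intermediate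
29 | bicyclic silyl enol ether, C1(OTES)=C2 (3S,6S,7R,8R,10R) | C=C1C(=O)O[C@H]2/C=C(/C)[C@@H]3C=C(O[Si](CC)(CC)CC)[C@@](C)(C[C@@H](OC(=O)/C(C)=C\C)[C@@H]12)O3 | intermediate
30 | bicyclic ketone, 1-oxo (3S,6S,7R,8R,10R) | C=C1C(=O)O[C@H]2/C=C(/C)[C@@H]3CC(=O)[C@@](C)(C[C@@H](OC(=O)/C(C)=C\C)[C@@H]12)O3 | intermediate
31 | CNP0213894.2, (1S,3S,6S,7R,8R,10R) | C=C1C(=O)O[C@H]2/C=C(/C)[C@@H]3C[C@H](O)[C@@](C)(C[C@@H](OC(=O)/C(C)=C\C)[C@@H]12)O3 | target

**Totals**
Total step count: 18. Longest linear sequence: 17 (steps 1 and 3–18; step 2 is a one-step branch).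

**Steps most likely to fail**

Step 17. The closure has to build the strain of the trans-bridged bicycle, so the alkylidene may be used up by intermolecular metathesis or decompose before it engages the hindered enol ether, and long heating may move the exocyclic lactone double bond. Fallback, setting out from 20 and reversing the order of the two ring closures: Dess–Martin oxidation gives aldehyde F1, Takai methylenation gives triene ketone F2, HF·pyridine gives alcohol F3, Yamaguchi esterification gives angelate F4, and TESOTf/Et3N gives silyl enol ether F5. Metathesis with the second-generation Grubbs catalyst should now close the unstrained five-membered ring first, giving the cyclic silyl enol ether F6, and mild acid gives the furanone F7, which carries the isopropenyl group on C3 and the vinyl lactone chain on C10 trans across the ring. A second ring-closing metathesis between the isopropenyl and C6 vinyl groups at high dilution then closes the nine-membered ether onto the rigid furanone and rejoins the route at 30.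

Step 3. C-alkylation of the fully substituted enolate may be slow, with competing elimination of the β-oxygenated triflate, O-alkylation, or incomplete facial control. Fallback, setting out from 4 and replacing sulfonate displacement by epoxide opening: (S)-glycidol is silylated (TESCl, imidazole) to (R)-triethylsilyl glycidyl ether F8. Enolate 7 is transmetalated with Et2AlCl and opens F8 at its terminal carbon (C9), again anti to the isopropenyl group. Cold aqueous work-up gives the hydroxy silyl ether 10 directly, which is silylated with TBSOTf as in step 5 to rejoin the route at 11, bypassing 6, 8 and 9.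

Step 10. Facial selectivity at C7 may be insufficient, or the allylmetal may add intramolecularly to the C1 ketone. Fallback, setting out from 17: borylation (B2pin2, Pd2(dba)3, toluene, 50 °C) gives the 2-(methoxycarbonyl)allylboronate F9. Its thermal allylboration of acrolein runs through a closed chair transition state with no free organometal and, after aqueous work-up, gives hydroxy ester 19, which is lactonized and desilylated to 20 as in step 10.

**Further compounds**
F1 | step 17 | acyclic aldehyde (3R,6S,7S,8R,10R), C2 as CHO | C=C1C(=O)O[C@@H](C=C)[C@H]1[C@H](O[Si](C)(C)C(C)(C)C)C[C@@](C)(O[C@@H](C=O)C(C)=C)C(C)=O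
F2 | step 17 | acyclic triene ketone with C3 vinyl (3S,6S,7S,8R,10R) | C=C1C(=O)O[C@@H](C=C)[C@H]1[C@H](O[Si](C)(C)C(C)(C)C)C[C@@](C)(O[C@@H](C=C)C(C)=C)C(C)=O
F3 | step 17 | acyclic C8 alcohol (3S,6S,7R,8R,10R) | C=C1C(=O)O[C@@H](C=C)[C@H]1[C@H](O)C[C@@](C)(O[C@@H](C=C)C(C)=C)C(C)=O
F4 | step 17 | acyclic C8 angelate (3S,6S,7R,8R,10R) | C=C1C(=O)O[C@@H](C=C)[C@H]1[C@H](OC(=O)/C(C)=C\C)C[C@@](C)(O[C@@H](C=C)C(C)=C)C(C)=O
F5 | step 17 | acyclic triethylsilyl enol ether (3S,6S,7R,8R,10R) | C=C1C(=O)O[C@@H](C=C)[C@H]1[C@H](OC(=O)/C(C)=C\C)C[C@@](C)(O[C@@H](C=C)C(C)=C)C(=C)O[Si](CC)(CC)CC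
F6 | step 17 | monocyclic 2,5-dihydrofuran silyl enol ether (3S,6S,7R,8R,10R) | C=C1C(=O)O[C@@H](C=C)[C@H]1[C@H](OC(=O)/C(C)=C\C)C[C@@]2(C)O[C@H](C(C)=C)C=C2O[Si](CC)(CC)CC
F7 | step 17 | monocyclic furan-3-one with C3 isopropenyl trans to the C10 chain (3S,6S,7R,8R,10R) | C=C1C(=O)O[C@@H](C=C)[C@H]1[C@H](OC(=O)/C(C)=C\C)C[C@@]2(C)O[C@H](C(C)=C)CC2=O
F8 | step 3 | (R)-triethylsilyl glycidyl ether | CC[Si](CC)(CC)OC[C@H]1CO1
F9 | step 10 | pinacol allylboronate from 17 (3R,8R,10R) | CC(=C)[C@H](CO[Si](C)(C)C(C)(C)C)O[C@](C)(C[C@@H](O[Si](C)(C)C(C)(C)C)/C=C(\CB1OC(C)(C)C(C)(C)O1)C(=O)OC)C(C)=O
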